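**Retrosynthetic overview**

- Ring numbering: C1 = acyl-bearing CH, C2, C3=C4 (C4 carries the 4-methylpent-3-enyl chain), C5, C6 = phenyl-bearing CH; C7 = ketone carbon.
- The route rests on C1. It is the α-carbon of the C7 aryl ketone and lies between allylic C2 and benzylic C6, so both ring bonds at C1 (C1–C2, C1–C6) are made by alkylating one aroylacetate carbon twice with a Z-configured 1,5-dielectrophile. The only ring, the cyclohexene, closes in that step.
- C6 is set by SN2 inversion of an (R)-benzylic methanesulfonate whose C–O centre comes from (S)-styrene oxide. C1 is set afterwards, once the ester is gone, by equilibration to the trans ketone.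
- The dielectrophile comes from acetylide opening of the epoxide, ynoate formation and syn-carbocupration with the 4-methylpent-3-enyl unit (this fixes the Z-alkene and leaves the two oxygens differentiated), then reduction, bromination and sulfonylation. The nucleophile is the MOM-protected allyl aroylacetate made from 2',4'-dihydroxy-6'-methoxyacetophenone.

Key step: step 11

Remark: conjugate bases formed by simple deprotonation (enolates, the acetylide, alkoxides) are not numbered; 17, 18 and 19 are carried as both epimers at the aroyl-bearing carbon (left undefined in their SMILES), which is of no consequence because that centre is equilibrated in step 12.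

Step 1
Reactants: 1 1-(2,4-dihydroxy-6-methoxyphenyl)ethanone (2',4'-dihydroxy-6'-methoxyacetophenone)
Product: 2 1-[2-methoxy-4,6-bis(methoxymethoxy)phenyl]ethanone
Conditions: NaH (2.4 equiv), DMF, 0 °C; MOMCl (2.4 equiv), 0 °C → rt
Reagents that add atoms: chloromethyl methyl ether (MOMCl), COCCl
Why: Williamson-type O-alkylation of both sodium phenoxides should cap the free and the hydrogen-bonded phenol alike, which is needed because a free ortho phenoxide would consume base and close to a 4-hydroxycoumarin in the carbonate condensation of step 2.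

Step 2
Reactants: 2 1-[2-methoxy-4,6-bis(methoxymethoxy)phenyl]ethanone
Product: 3 allyl 3-[2-methoxy-4,6-bis(methoxymethoxy)phenyl]-3-oxopropanoate
Conditions: NaH (2.5 equiv), diallyl carbonate (3 equiv), THF, reflux; then 1 M HCl, 0 °C
Reagents that add atoms: diallyl carbonate, C=CCOC(=O)OCC=C
Why: Crossed Claisen condensation (C-acylation of the methyl ketone enolate by a dialkyl carbonate) is driven by formation of the stabilised β-keto ester enolate, and the allyl ester is chosen because it can later be removed without acid, hydroxide or strong heating.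

Step 3
Reactants: 4 (S)-2-phenyloxirane ((S)-styrene oxide)
Product: 5 (1R)-1-phenylbut-3-yn-1-ol
Conditions: LiC≡CH·H2NCH2CH2NH2 (1.5 equiv), DMSO, 0 °C → rt; then H2O
Reagents that add atoms: lithium acetylide–ethylenediamine complex, [Li]C#C.NCCN
Why: SN2 opening of a monosubstituted epoxide by an acetylide in DMSO without Lewis acid should go at the unsubstituted carbon, so the C–O stereocentre of 4 is not touched and only its descriptor changes from S to R because phenyl now outranks the CH2 group.

Step 4
Reactants: 5 (1R)-1-phenylbut-3-yn-1-ol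
Product: 6 triethyl{[(1R)-1-phenylbut-3-yn-1-yl]oxy}silane
Conditions: TESCl, imidazole, CH2Cl2, 0 °C → rt
Reagents that add atoms: chlorotriethylsilane, CC[Si](Cl)(CC)CC
Why: Standard imidazole-mediated silylation; the triethylsilyl ether should withstand the organometallic, hydride and Appel steps that follow and can later be cleaved by HF quickly in the presence of an allylic bromide.

Step 5
Reactants: 6 triethyl{[(1R)-1-phenylbut-3-yn-1-yl]oxy}silane
Product: 7 methyl (5R)-5-phenyl-5-[(triethylsilyl)oxy]pent-2-ynoate
Conditions: n-BuLi, THF, −78 °C; ClCO2Me, −78 → 0 °C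
Reagents that add atoms: methyl chloroformate, COC(=O)Cl
Why: Deprotonation of the terminal alkyne and C-acylation of the lithium acetylide with a chloroformate is the standard route to alk-2-ynoates and leaves the silyl ether and the stereocentre untouched.

Step 6
Reactants: 7 methyl (5R)-5-phenyl-5-[(triethylsilyl)oxy]pent-2-ynoate; 8 5-bromo-2-methylpent-2-ene
Product: 12 methyl (2Z)-7-methyl-3-{(2R)-2-phenyl-2-[(triethylsilyl)oxy]ethyl}octa-2,6-dienoate, via Grignard reagent 9 (not isolated), via organocopper reagent 10 (not isolated), via alkenylcopper adduct 11 (not isolated)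
Conditions: 8, Mg, THF, rt; CuBr·SMe2 (1 equiv per Grignard), THF, −40 °C; 7, −78 °C; MeOH then aq. NH4Cl at −78 °C
Reagents that add atoms: none
Why: Syn-carbocupration (conjugate addition of a Grignard-derived organocopper reagent to an alk-2-ynoate in THF at −78 °C, with no free Grignard present and protonation before the adduct can isomerise through the allenoate) places the new chain and the new hydrogen cis, so the ester and the carbinol-bearing arm end up cis (2Z) as the ring closure requires.

Step 7
Reactants: 12 methyl (2Z)-7-methyl-3-{(2R)-2-phenyl-2-[(triethylsilyl)oxy]ethyl}octa-2,6-dienoate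
Product: 13 (2Z)-7-methyl-3-{(2R)-2-phenyl-2-[(triethylsilyl)oxy]ethyl}octa-2,6-dien-1-ol
Conditions: DIBAL-H (2.3 equiv), CH2Cl2, −78 °C; Rochelle salt work-up
Reagents that add atoms: none
Why: DIBAL-H reduces α,β-unsaturated esters by 1,2-addition to the allylic alcohol without touching the alkene geometry or the silyl ether.

Step 8
Reactants: 13 (2Z)-7-methyl-3-{(2R)-2-phenyl-2-[(triethylsilyl)oxy]ethyl}octa-2,6-dien-1-ol
Product: 14 {[(1R,3Z)-5-bromo-3-(4-methylpent-3-en-1-yl)-1-phenylpent-3-en-1-yl]oxy}triethylsilane
Conditions: CBr4, PPh3, CH2Cl2, −20 → 0 °C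
Reagents that add atoms: carbon tetrabromide, BrC(Br)(Br)Br
Why: Appel bromination converts the primary allylic alcohol into the bromide by SN2 displacement of the oxyphosphonium ion under nearly neutral conditions, without allylic transposition or Z/E isomerisation, while the secondary oxygen stays masked.

Step 9
Reactants: 14 {[(1R,3Z)-5-bromo-3-(4-methylpent-3-en-1-yl)-1-phenylpent-3-en-1-yl]oxy}triethylsilane
Product: 15 (1R,3Z)-5-bromo-3-(4-methylpent-3-en-1-yl)-1-phenylpent-3-en-1-ol
Conditions: HF·pyridine, THF, 0 °C; cold aq. NaHCO3 work-up, used at once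
Reagents that add atoms: none
Why: Fluoride-driven Si–O cleavage under weakly acidic conditions frees the carbinol without forming an alkoxide, which would displace the allylic bromide intramolecularly, and the fast cleavage of a TES ether keeps the exposure short.

Step 10
Reactants: 15 (1R,3Z)-5-bromo-3-(4-methylpent-3-en-1-yl)-1-phenylpent-3-en-1-ol
Product: 16 (1R,3Z)-5-bromo-3-(4-methylpent-3-en-1-yl)-1-phenylpent-3-en-1-yl methanesulfonate
Conditions: Ms2O, Et3N, CH2Cl2, −40 °C; cold work-up, used at once without chromatography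
Reagents that add atoms: methanesulfonic anhydride, CS(=O)(=O)OS(C)(=O)=O
Why: O-Sulfonylation makes the benzylic leaving group without breaking the C–O bond, so the R configuration is retained, and the anhydride (no chloride) avoids premature SN2 exchange at the benzylic carbon.

Step 11
Reactants: 3 allyl 3-[2-methoxy-4,6-bis(methoxymethoxy)phenyl]-3-oxopropanoate; 16 (1R,3Z)-5-bromo-3-(4-methylpent-3-en-1-yl)-1-phenylpent-3-en-1-yl methanesulfonate
Product: 18 allyl (6S)-1-[2-methoxy-4,6-bis(methoxymethoxy)benzoyl]-4-(4-methylpent-3-en-1-yl)-6-phenylcyclohex-3-ene-1-carboxylate (both C1 epimers), via C-allylated keto ester 17 (not isolated)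
Conditions: 3, NaH (2.2 equiv), THF (ca. 0.03 M), 0 °C; 16 in THF, −20 °C → rt; then 40 °C
Reagents that add atoms: none
Why: Two enolate alkylations on one carbon, the closest known type being cycloalkylation of a malonate or β-keto ester with a dihalide or halo sulfonate: the chelated sodium enolate of 3 first displaces the primary allylic bromide of 16 at carbon (C1–C2, giving 17), the second equivalent of hydride regenerates an enolate, and this attacks C6 from the face opposite the methanesulfonate (C1–C6). The cyclohexene closes in a 6-(enolexo)-exo-tet mode, the Z-alkene of 16 holding C2 and C5 cis so that the reacting carbons are within reach. C6 is controlled by the substrate: backside SN2 inverts the (R)-carbinol carbon derived from 4 to the configuration of the target (it reads 6S in 18 only because the quaternary C1 outranks phenyl), whereas the quaternary C1 forms as a mixture that is erased in step 12. The step needs site selectivity (primary allylic bromide before secondary benzylic sulfonate, inherent in their SN2 rates), C- over O-alkylation (a six-membered carbocycle against an eight-membered enol ether), and substitution over E2 or ionisation at C6, which the weakly basic stabilised enolate, the non-ionising solvent and the intramolecular delivery are expected to secure. Sodium in THF is chosen so that NaBr precipitates and no soluble bromide can re-displace the sulfonate and erode the configuration.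

Step 12
Reactants: 18 allyl (6S)-1-[2-methoxy-4,6-bis(methoxymethoxy)benzoyl]-4-(4-methylpent-3-en-1-yl)-6-phenylcyclohex-3-ene-1-carboxylate
Product: 21 [2-methoxy-4,6-bis(methoxymethoxy)phenyl][(1R,6R)-4-(4-methylpent-3-en-1-yl)-6-phenylcyclohex-3-en-1-yl]methanone, via keto acid 19 (not isolated), via cis ketone 20 (not isolated)
Conditions: Pd(PPh3)4 (5 mol%), morpholine, THF, rt → 50 °C; then NaOMe, MeOH, 50 °C
Reagents that add atoms: none
Why: Tsuji–Trost deallylation (the π-allyl palladium is captured by morpholine) unmasks the β-keto acid, which loses CO2; ketonisation may give the cis epimer first, and methoxide then equilibrates C1 through the enolate to the trans diequatorial ketone, which sets C1 as R while the non-enolisable C6 is untouched.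

Step 13
Reactants: 21 [2-methoxy-4,6-bis(methoxymethoxy)phenyl][(1R,6R)-4-(4-methylpent-3-en-1-yl)-6-phenylcyclohex-3-en-1-yl]methanone
Product: 22 (2,4-dihydroxy-6-methoxyphenyl)[(1R,6R)-4-(4-methylpent-3-en-1-yl)-6-phenylcyclohex-3-en-1-yl]methanone (target)
Conditions: 3 M HCl, MeOH, 45 °C
Reagents that add atoms: none
Why: Acid-catalysed methanolysis of the two aryl MOM acetals; the mild acid and moderate temperature are meant to spare the two trisubstituted alkenes, and C1 remains at its thermodynamically preferred trans configuration.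

**Compound list**

1 | 1-(2,4-dihydroxy-6-methoxyphenyl)ethanone | CC(=O)c1c(O)cc(O)cc1OC | starting material
2 | 1-[2-methoxy-4,6-bis(methoxymethoxy)phenyl]ethanone | CC(=O)c1c(OCOC)cc(OCOC)cc1OC | intermediate
3 | allyl 3-[2-methoxy-4,6-bis(methoxymethoxy)phenyl]-3-oxopropanoate | COc1cc(OCOC)cc(OCOC)c1C(=O)CC(=O)OCC=C | intermediate
4 | (S)-2-phenyloxirane | C1O[C@H]1c1ccccc1 | starting material
5 | (1R)-1-phenylbut-3-yn-1-ol | C#CC[C@@H](O)c1ccccc1 | intermediate
6 | triethyl{[(1R)-1-phenylbut-3-yn-1-yl]oxy}silane | C#CC[C@@H](O[Si](CC)(CC)CC)c1ccccc1 | intermediate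
7 | methyl (5R)-5-phenyl-5-[(triethylsilyl)oxy]pent-2-ynoate | COC(=O)C#CC[C@@H](O[Si](CC)(CC)CC)c1ccccc1 | intermediate
8 | 5-bromo-2-methylpent-2-ene | CC(C)=CCCBr | starting material
9 | (4-methylpent-3-en-1-yl)magnesium bromide | CC(C)=CCC[Mg]Br | intermediate (not isolated)
10 | (4-methylpent-3-en-1-yl)copper, magnesium bromide complex (drawn as the monomer) | CC(C)=CCC[Cu] | intermediate (not isolated)
11 | methyl (2E)-2-cuprio-7-methyl-3-{(2R)-2-phenyl-2-[(triethylsilyl)oxy]ethyl}octa-2,6-dienoate (drawn C-bound; Cu cis to the new chain) | COC(=O)/C([Cu])=C(\C[C@@H](O[Si](CC)(CC)CC)c1ccccc1)CCC=C(C)C | intermediate (not isolated)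
12 | methyl (2Z)-7-methyl-3-{(2R)-2-phenyl-2-[(triethylsilyl)oxy]ethyl}octa-2,6-dienoate | COC(=O)/C=C(\C[C@@H](O[Si](CC)(CC)CC)c1ccccc1)CCC=C(C)C | intermediate
13 | (2Z)-7-methyl-3-{(2R)-2-phenyl-2-[(triethylsilyl)oxy]ethyl}octa-2,6-dien-1-ol | OC/C=C(\C[C@@H](O[Si](CC)(CC)CC)c1ccccc1)CCC=C(C)C | intermediate
14 | {[(1R,3Z)-5-bromo-3-(4-methylpent-3-en-1-yl)-1-phenylpent-3-en-1-yl]oxy}triethylsilane | BrC/C=C(\C[C@@H](O[Si](CC)(CC)CC)c1ccccc1)CCC=C(C)C | intermediate
15 | (1R,3Z)-5-bromo-3-(4-methylpent-3-en-1-yl)-1-phenylpent-3-en-1-ol | BrC/C=C(\C[C@@H](O)c1ccccc1)CCC=C(C)C | intermediate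
16 | (1R,3Z)-5-bromo-3-(4-methylpent-3-en-1-yl)-1-phenylpent-3-en-1-yl methanesulfonate | BrC/C=C(\C[C@@H](OS(C)(=O)=O)c1ccccc1)CCC=C(C)C | intermediate
17 | allyl (4Z,7R)-2-[2-methoxy-4,6-bis(methoxymethoxy)benzoyl]-5-(4-methylpent-3-en-1-yl)-7-[(methylsulfonyl)oxy]-7-phenylhept-4-enoate (C2 epimers) | COc1cc(OCOC)cc(OCOC)c1C(=O)C(C(=O)OCC=C)C/C=C(\C[C@@H](OS(C)(=O)=O)c1ccccc1)CCC=C(C)C | intermediate (not isolated)
18 | allyl (6S)-1-[2-methoxy-4,6-bis(methoxymethoxy)benzoyl]-4-(4-methylpent-3-en-1-yl)-6-phenylcyclohex-3-ene-1-carboxylate (both C1 epimers) | COc1cc(OCOC)cc(OCOC)c1C(=O)C1(C(=O)OCC=C)CC=C(CCC=C(C)C)C[C@H]1c1ccccc1 | intermediate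
19 | (6S)-1-[2-methoxy-4,6-bis(methoxymethoxy)benzoyl]-4-(4-methylpent-3-en-1-yl)-6-phenylcyclohex-3-ene-1-carboxylic acid (both C1 epimers, held as the morpholinium salt) | COc1cc(OCOC)cc(OCOC)c1C(=O)C1(C(=O)O)CC=C(CCC=C(C)C)C[C@H]1c1ccccc1 | intermediate (not isolated)
20 | [2-methoxy-4,6-bis(methoxymethoxy)phenyl][(1S,6R)-4-(4-methylpent-3-en-1-yl)-6-phenylcyclohex-3-en-1-yl]methanone (cis) | COc1cc(OCOC)cc(OCOC)c1C(=O)[C@H]1CC=C(CCC=C(C)C)C[C@H]1c1ccccc1 | intermediate (not isolated)
21 | [2-methoxy-4,6-bis(methoxymethoxy)phenyl][(1R,6R)-4-(4-methylpent-3-en-1-yl)-6-phenylcyclohex-3-en-1-yl]methanone (trans) | COc1cc(OCOC)cc(OCOC)c1C(=O)[C@@H]1CC=C(CCC=C(C)C)C[C@H]1c1ccccc1 | intermediate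
22 | (2,4-dihydroxy-6-methoxyphenyl)[(1R,6R)-4-(4-methylpent-3-en-1-yl)-6-phenylcyclohex-3-en-1-yl]methanone | COc1cc(O)cc(O)c1C(=O)[C@@H]1CC=C(CCC=C(C)C)C[C@H]1c1ccccc1 | target

**Step count and risks**

Total step count: 13. Longest linear sequence: 11 steps (4 → 22, steps 3–13); the keto ester branch (1 → 3) has 2 steps.

Steps most likely to fail:

Step 11. E2 loss of methanesulfonate towards the phenyl-conjugated diene, or ionisation at C6, may outrun attack by the congested trisubstituted enolate, and the benzylic sulfonate of 16 (made in step 10 and not stored) may not survive until the second alkylation. The fallback sets out from 3 and 14 and comes back at 18. C-Allylation of 3 with the silyl-protected bromide 14 (K2CO3, acetone, rt) should give allyl (4Z,7R)-2-[2-methoxy-4,6-bis(methoxymethoxy)benzoyl]-5-(4-methylpent-3-en-1-yl)-7-phenyl-7-[(triethylsilyl)oxy]hept-4-enoate F1. HF·pyridine in THF would then free the carbinol to allyl (4Z,7R)-7-hydroxy-2-[2-methoxy-4,6-bis(methoxymethoxy)benzoyl]-5-(4-methylpent-3-en-1-yl)-7-phenylhept-4-enoate F2. The ring would be closed without base or an isolated sulfonate by intramolecular Mitsunobu C-alkylation ((cyanomethylene)tributylphosphorane, toluene, 80 °C), the oxyphosphonium being displaced with inversion by the keto ester carbon to give 18.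

Step 9. Once the carbinol is freed it can displace the allylic bromide intramolecularly (six-membered cyclic ether), and HF may solvolyse the allylic bromide. The fallback sets out from 13 and comes back at 16. Fluoride desilylation of 13 (TBAF, THF, 0 °C), at a stage where no leaving group is present, would give (1R,3Z)-3-(4-methylpent-3-en-1-yl)-1-phenylpent-3-ene-1,5-diol F3. Both hydroxyls would be sulfonylated together (Ms2O, Et3N, THF, −40 °C) to (1R,3Z)-3-(4-methylpent-3-en-1-yl)-1-phenylpent-3-ene-1,5-diyl dimethanesulfonate F4, kept in solution. LiBr (1.0 equiv, −40 → −20 °C) would then exchange only the far more reactive primary allylic sulfonate, giving 16 without a hydroxy bromide ever being present.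

Step 12. Ketonisation of the enol under kinetic control may give mainly the cis ketone, the hindered 2,6-disubstituted aryl ketone may equilibrate only slowly under methoxide, and π-allyl palladium may re-alkylate the enolate. The fallback sets out from 2 and 16 and comes back at 21. Claisen condensation of 2 with dimethyl carbonate (NaH, THF, reflux) would give methyl 3-[2-methoxy-4,6-bis(methoxymethoxy)phenyl]-3-oxopropanoate F5. The cycloalkylation of step 11, run on F5 with 16, would give methyl (6S)-1-[2-methoxy-4,6-bis(methoxymethoxy)benzoyl]-4-(4-methylpent-3-en-1-yl)-6-phenylcyclohex-3-ene-1-carboxylate F6. Krapcho dealkoxycarbonylation (NaCl, wet DMSO, 150 °C) would remove the ester by SN2 demethylation and loss of CO2 at a temperature at which ketone and enolate equilibrate, so the trans ketone 21 should result without palladium.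

**Further compounds**

F1 | step 11 | allyl (4Z,7R)-2-[2-methoxy-4,6-bis(methoxymethoxy)benzoyl]-5-(4-methylpent-3-en-1-yl)-7-phenyl-7-[(triethylsilyl)oxy]hept-4-enoate | COc1cc(OCOC)cc(OCOC)c1C(=O)C(C(=O)OCC=C)C/C=C(\C[C@@H](O[Si](CC)(CC)CC)c1ccccc1)CCC=C(C)C
F2 | step 11 | allyl (4Z,7R)-7-hydroxy-2-[2-methoxy-4,6-bis(methoxymethoxy)benzoyl]-5-(4-methylpent-3-en-1-yl)-7-phenylhept-4-enoate | COc1cc(OCOC)cc(OCOC)c1C(=O)C(C(=O)OCC=C)C/C=C(\C[C@@H](O)c1ccccc1)CCC=C(C)C
F3 | step 9 | (1R,3Z)-3-(4-methylpent-3-en-1-yl)-1-phenylpent-3-ene-1,5-diol | OC/C=C(\C[C@@H](O)c1ccccc1)CCC=C(C)C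
F4 | step 9 | (1R,3Z)-3-(4-methylpent-3-en-1-yl)-1-phenylpent-3-ene-1,5-diyl dimethanesulfonate | CS(=O)(=O)OC/C=C(\C[C@@H](OS(C)(=O)=O)c1ccccc1)CCC=C(C)C
F5 | step 12 | methyl 3-[2-methoxy-4,6-bis(methoxymethoxy)phenyl]-3-oxopropanoate | COC(=O)CC(=O)c1c(OC)cc(OCOC)cc1OCOC
F6 | step 12 | methyl (6S)-1-[2-methoxy-4,6-bis(methoxymethoxy)benzoyl]-4-(4-methylpent-3-en-1-yl)-6-phenylcyclohex-3-ene-1-carboxylate | COc1cc(OCOC)cc(OCOC)c1C(=O)C1(C(=O)OC)CC=C(CCC=C(C)C)C[C@H]1c1ccccc1
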